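The route rests on cutting the bond between the guaiacyl benzylic CH2 and C4 of the oxolane. It exploits one feature. The cis pair C3 (CH2OAc)/C4 (benzyl) of the oxolane becomes a trans pair once C5, C4, C3 and the acetoxymethyl carbon are redrawn as a γ-butyrolactone. In one flask, a lithiated catechol-aldehyde dithiane adds to (5R)-menthyloxybutenolide. The resulting lithium enolate, the true precursor, is benzylated by the vanillyl bromide anti to the dithianyl group. That operation assembles all skeletal carbons and fixes both carbon-substituted ring stereocentres from one acetal centre. Hydride reduction expels the auxiliary, and acid then switches the ring to the 2-aryl oxolane.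

Key step: step 3

Assumption: (5R)-5-(l-menthyloxy)furan-2(5H)-one is taken as a purchasable chiral reagent, and the benzylic carbinol centre formed in the hydride step is left undefined because both epimers converge in the following ring closure.

Step 1
Reactants: 1 3,4-bis(benzyloxy)benzaldehyde
Product: 2 2-[3,4-bis(benzyloxy)phenyl]-1,3-dithiane
Conditions: HS(CH2)3SH, BF3·OEt2 (cat.), CH2Cl2, 0 °C to rt
Reagents that add atoms: propane-1,3-dithiol, SCCCS
Why: Lewis-acid-catalysed dithioacetalisation turns the formyl carbon into a Corey–Seebach acyl-anion equivalent, the aryl benzyl ethers tolerate catalytic BF3·OEt2 at this temperature, and no stereocentre is formed.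

Step 2
Reactants: 3 [4-(benzyloxy)-3-methoxyphenyl]methanol
Product: 4 1-(benzyloxy)-4-(bromomethyl)-2-methoxybenzene
Conditions: PBr3, Et2O, 0 °C; used without storage
Reagents that add atoms: phosphorus tribromide, BrP(Br)Br
Why: PBr3 bromination (SN2 displacement of the phosphite ester by bromide) is reliable for electron-rich primary benzylic alcohols, and immediate use avoids self-alkylation of the labile bromide.

Step 3
Reactants: 2 2-[3,4-bis(benzyloxy)phenyl]-1,3-dithiane; 5 (5R)-5-[(1R,2S,5R)-menthyloxy]furan-2(5H)-one; 4 1-(benzyloxy)-4-(bromomethyl)-2-methoxybenzene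
Product: 8 (3R,4R,5R)-3-[4-(benzyloxy)-3-methoxybenzyl]-4-{2-[3,4-bis(benzyloxy)phenyl]-1,3-dithian-2-yl}-5-[(1R,2S,5R)-menthyloxy]oxolan-2-one, via lithiated dithiane 6 (not isolated), via lithium enolate 7 (not isolated)
Conditions: 2, n-BuLi, THF, −78 to −20 °C; 5, −78 °C; then 4, DMPU, −78 °C to rt
Reagents that add atoms: none
Why: This is a tandem Michael addition–enolate alkylation (three-component coupling on a chiral γ-alkoxybutenolide): the soft, sulfur- and aryl-stabilised carbanion 6 adds 1,4 to 5, and the lithium enolate 7 so formed displaces bromide from 4 in an SN2 C-benzylation that makes the ArCH2–C3 bond. The closest known reaction type is the conjugate addition of lithiated aryl dithioacetals to butenolides with in situ trapping by benzylic halides, familiar from dibenzylbutyrolactone lignan chemistry. No ring is closed, because the lactone serves only as a temporary template. C4 of the lactone (later oxolane C3) is set by attack anti to the C5 menthyloxy group, and C3 (later oxolane C4) by approach of 4 anti to the very large dithianyl substituent on the flat enolate, which should give the 3,4-trans-4,5-trans lactone. The step needs 1,4- over 1,2-addition (secured by the delocalised anion and the unhindered cyclic enoate), C- over O-alkylation (soft benzylic bromide, lithium loosened by DMPU) and mono-alkylation (the remaining α-C–H is tertiary and flanked by two bulky groups). After the later ring switch this trans relation reads as the cis C3/C4 relation of the target.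

Step 4
Reactants: 8 the tandem adduct
Product: 9 (3R,4R,5R)-3-[4-(benzyloxy)-3-methoxybenzyl]-4-[3,4-bis(benzyloxy)benzoyl]-5-[(1R,2S,5R)-menthyloxy]oxolan-2-one
Conditions: HgO, BF3·OEt2, THF–H2O (85:15), rt
Reagents that add atoms: water, O
Why: Thiophilic Hg(II)-assisted dithioacetal hydrolysis frees the aryl ketone under acidic, non-enolising conditions that lactone, acetal and benzyl ethers tolerate, and the centre next to the new ketone already sits in the thermodynamically preferred all-trans arrangement.

Step 5
Reactants: 9 the keto lactone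
Product: 10 (2R,3R)-2-[4-(benzyloxy)-3-methoxybenzyl]-3-{[3,4-bis(benzyloxy)phenyl](hydroxy)methyl}butane-1,4-diol (carbinol epimers)
Conditions: LiAlH4 (excess), THF, 0 °C to rt; Rochelle salt work-up
Reagents that add atoms: none
Why: In this exhaustive LiAlH4 reduction the ketone is reduced first, the lactone then opens, and the released hemiacetal alkoxide expels menthoxide to an aldehyde that is reduced as well, so the auxiliary leaves in the same operation, the two backbone stereocentres are untouched, and the new carbinol centre need not be controlled.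

Step 6
Reactants: 10 the triol
Product: 11 {(2S,3R,4R)-2-[3,4-bis(benzyloxy)phenyl]-4-[4-(benzyloxy)-3-methoxybenzyl]oxolan-3-yl}methanol
Conditions: camphorsulfonic acid (cat.), CH2Cl2, 0 °C to rt, stopped at consumption of 10
Reagents that add atoms: none
Why: In this acid-catalysed SN1 cyclodehydration the p-alkoxybenzylic cation is captured 5-exo by the hydroxymethyl on the benzyl-bearing carbon (the other primary hydroxyl could only form an oxetane), and C2 is set under substrate control with the aryl group trans to the C3 hydroxymethyl, since reversible ionisation drains the crowded all-cis isomer.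

Step 7
Reactants: 11 the oxolane alcohol
Product: 12 {(2S,3R,4R)-2-[3,4-bis(benzyloxy)phenyl]-4-[4-(benzyloxy)-3-methoxybenzyl]oxolan-3-yl}methyl acetate
Conditions: Ac2O, pyridine, DMAP (cat.), CH2Cl2, rt
Reagents that add atoms: acetic anhydride, CC(=O)OC(C)=O
Why: DMAP-catalysed O-acetylation meets only one free hydroxyl because all three phenols are still benzylated, so no chemoselectivity is needed.

Step 8
Reactants: 12 the tri-O-benzyl acetate
Product: 13 [(2S,3R,4R)-2-(3,4-dihydroxyphenyl)-4-(4-hydroxy-3-methoxybenzyl)oxolan-3-yl]methyl acetate (target)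
Conditions: H2 (1 atm), 10% Pd/C, EtOAc, rt, stopped after uptake of 3 equiv
Reagents that add atoms: none
Why: Catalytic hydrogenolysis cleaves the three aryl benzyl ethers faster than the ring C2–O benzylic bond in neutral EtOAc, and the acetate and all stereocentres are inert to these conditions.

Compound list
1 | 3,4-bis(benzyloxy)benzaldehyde | O=Cc1ccc(OCc2ccccc2)c(OCc2ccccc2)c1 | starting material
2 | 2-[3,4-bis(benzyloxy)phenyl]-1,3-dithiane | C1(c2ccc(OCc3ccccc3)c(OCc3ccccc3)c2)SCCCS1 | intermediate
3 | [4-(benzyloxy)-3-methoxyphenyl]methanol | COc1cc(CO)ccc1OCc1ccccc1 | starting material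
4 | 1-(benzyloxy)-4-(bromomethyl)-2-methoxybenzene | COc1cc(CBr)ccc1OCc1ccccc1 | intermediate
5 | (5R)-5-[(1R,2S,5R)-menthyloxy]furan-2(5H)-one | CC(C)[C@@H]1CC[C@@H](C)C[C@H]1O[C@H]2C=CC(=O)O2 | starting material
6 | 2-lithio-2-[3,4-bis(benzyloxy)phenyl]-1,3-dithiane (lithiated dithiane) | [Li]C1(c2ccc(OCc3ccccc3)c(OCc3ccccc3)c2)SCCCS1 | intermediate
7 | lithium enolate of (4R,5R)-4-{2-[3,4-bis(benzyloxy)phenyl]-1,3-dithian-2-yl}-5-menthyloxyoxolan-2-one | CC(C)[C@@H]1CC[C@@H](C)C[C@H]1O[C@@H]2OC(O[Li])=C[C@H]2C3(c4ccc(OCc5ccccc5)c(OCc5ccccc5)c4)SCCCS3 | intermediate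
8 | (3R,4R,5R)-3-[4-(benzyloxy)-3-methoxybenzyl]-4-{2-[3,4-bis(benzyloxy)phenyl]-1,3-dithian-2-yl}-5-[(1R,2S,5R)-menthyloxy]oxolan-2-one | CC(C)[C@@H]1CC[C@@H](C)C[C@H]1O[C@@H]2OC(=O)[C@H](Cc3ccc(OCc4ccccc4)c(OC)c3)[C@H]2C5(c6ccc(OCc7ccccc7)c(OCc7ccccc7)c6)SCCCS5 | intermediate
9 | (3R,4R,5R)-3-[4-(benzyloxy)-3-methoxybenzyl]-4-[3,4-bis(benzyloxy)benzoyl]-5-[(1R,2S,5R)-menthyloxy]oxolan-2-one | CC(C)[C@@H]1CC[C@@H](C)C[C@H]1O[C@@H]2OC(=O)[C@H](Cc3ccc(OCc4ccccc4)c(OC)c3)[C@H]2C(=O)c5ccc(OCc6ccccc6)c(OCc6ccccc6)c5 | intermediate
10 | (2R,3R)-2-[4-(benzyloxy)-3-methoxybenzyl]-3-{[3,4-bis(benzyloxy)phenyl](hydroxy)methyl}butane-1,4-diol, carbinol centre undefined | OC(c1ccc(OCc2ccccc2)c(OCc2ccccc2)c1)[C@@H](CO)[C@H](CO)Cc1ccc(OCc2ccccc2)c(OC)c1 | intermediate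
11 | {(2S,3R,4R)-2-[3,4-bis(benzyloxy)phenyl]-4-[4-(benzyloxy)-3-methoxybenzyl]oxolan-3-yl}methanol | COc1cc(C[C@H]2CO[C@H](c3ccc(OCc4ccccc4)c(OCc4ccccc4)c3)[C@H]2CO)ccc1OCc1ccccc1 | intermediate
12 | {(2S,3R,4R)-2-[3,4-bis(benzyloxy)phenyl]-4-[4-(benzyloxy)-3-methoxybenzyl]oxolan-3-yl}methyl acetate | COc1cc(C[C@H]2CO[C@H](c3ccc(OCc4ccccc4)c(OCc4ccccc4)c3)[C@H]2COC(C)=O)ccc1OCc1ccccc1 | intermediate
13 | [(2S,3R,4R)-2-(3,4-dihydroxyphenyl)-4-(4-hydroxy-3-methoxybenzyl)oxolan-3-yl]methyl acetate | COc1cc(C[C@H]2CO[C@H](c3ccc(O)c(O)c3)[C@H]2COC(C)=O)ccc1O | target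

Total step count: 8. Longest linear sequence: 7 (steps 1, 3, 4, 5, 6, 7, 8).

Steps most likely to fail

Step 3. C-benzylation of the crowded enolate may be slow, so that proton transfer, retro-Michael loss of the dithiane anion or erosion of the anti selectivity competes.
- The fallback sets out from enolate 7, generated as before from 2 and 5.
- It forms the same bond with a much more reactive electrophile, commercial 4-(benzyloxy)-3-methoxybenzaldehyde, added at −78 °C. This gives the aldol adduct F1, with either carbinol epimer acceptable.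
- Ionic hydrogenation (Et3SiH, CF3CO2H, CH2Cl2, −20 to 0 °C) then removes the p-alkoxybenzylic hydroxyl through its stabilised cation.
- The dithiane and the acyloxy-deactivated acetal stay intact, and the route is rejoined at 8.

Step 4. Once the ketone is free, β-elimination of the acyloxy or menthyloxy group from the neighbouring acetal carbon may intervene. Epimerisation next to the ketone, or sluggish hydrolysis of the hindered dithiane, are the other possibilities.
- The fallback sets out from 8 and reverses the order of events.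
- LiAlH4 first removes lactone, acetal and auxiliary to give the dithiane diol F2, which carries no good leaving group β to the masked carbonyl.
- Thiophilic hydrolysis then gives the keto diol F3, which rests as its five-membered cyclic hemiketal.
- NaBH4 in MeOH reduces F3 through the open form, and the route is rejoined at 10.

Step 6. The benzylic cation may be captured irreversibly by the electron-rich guaiacyl ring (Friedel–Crafts closure to a tetralin), or the 2,3-trans preference may be incomplete at short contact times.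
- The fallback sets out from 10 and closes the ring through a neutral p-quinone methide instead of a cation.
- Neutral hydrogenolysis (H2, Pd/C, EtOAc–EtOH) gives the free-phenol hexaol F4.
- The p-hydroxybenzylic alcohol of F4 ionises at far lower acidity (dilute AcOH in aqueous THF). The hydroxymethyl group then adds to the quinone methide to give 3-O-demethyllariciresinol F5.
- Immobilised Candida antarctica lipase B with vinyl acetate in MTBE–THF acetylates the primary aliphatic hydroxyl in preference to the phenols.
- The route is rejoined at 13, bypassing steps 7 and 8.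

Further compounds
F1 | step 3 | (3S,4R,5R)-3-{[4-(benzyloxy)-3-methoxyphenyl](hydroxy)methyl}-4-{2-[3,4-bis(benzyloxy)phenyl]-1,3-dithian-2-yl}-5-[(1R,2S,5R)-menthyloxy]oxolan-2-one, carbinol centre undefined | CC(C)[C@@H]1CC[C@@H](C)C[C@H]1O[C@@H]2OC(=O)[C@H](C(O)c3ccc(OCc4ccccc4)c(OC)c3)[C@H]2C5(c6ccc(OCc7ccccc7)c(OCc7ccccc7)c6)SCCCS5
F2 | step 4 | (2R,3R)-2-[4-(benzyloxy)-3-methoxybenzyl]-3-{2-[3,4-bis(benzyloxy)phenyl]-1,3-dithian-2-yl}butane-1,4-diol | OC[C@H](Cc1ccc(OCc2ccccc2)c(OC)c1)[C@H](CO)C1(c2ccc(OCc3ccccc3)c(OCc3ccccc3)c2)SCCCS1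
F3 | step 4 | (2R,3R)-1-[3,4-bis(benzyloxy)phenyl]-3-[4-(benzyloxy)-3-methoxybenzyl]-4-hydroxy-2-(hydroxymethyl)butan-1-one (open form of the cyclic hemiketal) | O=C(c1ccc(OCc2ccccc2)c(OCc2ccccc2)c1)[C@@H](CO)[C@H](CO)Cc1ccc(OCc2ccccc2)c(OC)c1
F4 | step 6 | (2R,3R)-2-[(3,4-dihydroxyphenyl)(hydroxy)methyl]-3-(4-hydroxy-3-methoxybenzyl)butane-1,4-diol, carbinol centre undefined | OC(c1ccc(O)c(O)c1)[C@@H](CO)[C@H](CO)Cc1ccc(O)c(OC)c1
F5 | step 6 | 4-[(2S,3R,4R)-4-(4-hydroxy-3-methoxybenzyl)-3-(hydroxymethyl)oxolan-2-yl]benzene-1,2-diol (3-O-demethyllariciresinol) | COc1cc(C[C@H]2CO[C@H](c3ccc(O)c(O)c3)[C@H]2CO)ccc1O
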